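Late in the summer run J reads 1.0% at 5.00 min, while the winter run, with the same J and G but less L, still reads 18.4% at 5.00 min, so I compare the pace of the loss of J between these two runs.

| flask | J | L | G | remark | time |
|---|---|---|---|---|---|
| winter | 0.10 M | 2 mol% | 2.6 mM | run made earlier |  |
| summer | 0.10 M | 8 mol% | 2.6 mM | run made earlier |  |
| dusk | 0.15 M | 4 mol% | 2.6 mM | run made earlier |  |
| flask | 0.10 M | 4 mol% | 2.6 mM |  | 4.0 min |

- winter (time / min: J / %, X / %): 0.417: 87.3, 14.1; 0.667: 81.6, 18.3; 0.833: 76.0, 22.4; 1.33: 64.4, 36.6; 2.00: 53.0, 46.4; 3.00: 38.3, 64.0; 5.00: 18.4, 81.8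
- summer (time / min: J / %, X / %): 0.667: 31.7, 67.7; 1.33: 9.2, 89.7; 2.00: 3.5, 97.5; 3.00: 0.6, 98.7; 4.00: 1.8, 98.8; 5.00: 1.0, 99.9
- dusk (time / min: J / %, X / %): 0.417: 65.7, 32.1; 0.667: 51.3, 47.9; 1.33: 25.3, 74.5; 2.50: 3.2, 94.5; 5.00: 2.6, 98.2

(each reading ± 1 percentage point)

- the reaction counts as stopped when no species that holds the J changes by six tenths of a point or more over the second half of the time

1. at 4.0 min, what has stopped the reaction, if anything has (no working catalyst is left / all of J has reacted / forward and back rates have come level / it is still moving)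
2. share of the J used up at 4.0 min
3. X at 4.0 min, in percent of the J charged

I read the fall of J in these two runs as a pseudo-first-order decay, and the last winter reading gives a rate constant of 0.339 min⁻¹, while the summer reading at 1.33 min gives 1.79 min⁻¹. Read between these two runs, the order in L is 1.20, which puts this flask, at 4 mol%, at 0.779 min⁻¹. I carry 3.12, the number of lifetimes in the run, rate constant times time. The winter run, with half this L, would get 1.35 lifetimes in the same time, fewer than this flask, so I expect 25.9% of J left there against 4.42% here. My reckoning therefore uses 95.6% of J, and over the second half of this flask J should fall by 17 percentage points, which is no stop under the rule.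

The forecast is lower than my figure, with 93.5% of J used (89% to 97%) and 93% of X (88% to 97%), and it says it is still moving: “J is still falling”.

The flask gives 95.9% used and 95.7% of X, and the answer on stopping is it is still moving.

    J + Z ⇌ Q, settled at all times (K = 30.0 M⁻¹)
    E ⇌ Z (K = 2.00, k = 0.890 s⁻¹)
    Z ⇌ L + X (K = 4.00 M, k = 83.0 s⁻¹)
    L + G ⇌ D (K = 470 M⁻¹, k = 36.0 M⁻¹ s⁻¹)
    J + L ⇌ E (K = 20.0 M⁻¹, k = 10.0 M⁻¹ s⁻¹)

In this flask J falls by 18 points between 2.00 min and 4.00 min, where 3.12 lifetimes gave me 17 points. The neighbour charged with 1 mol% of L, its other charges and time as here, has a reckoned rate constant of 0.147 min⁻¹, hence 0.588 lifetimes and 55.5% of J left by the same reckoning. That neighbour holds 55.1% of J and 44.8% of X at 4.00 min.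

The data are calculated for substances that don't exist.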